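**Retrosynthetic overview** (carotenoid numbering: ring C1–C6, chain from C7)

1. The target, (6S)-ε,ψ-carotene, is cut at C11=C12 by a Wittig disconnection into the ring-bearing C15 phosphonium salt 13 and the acyclic C25 polyenal 20; 20 comes from pseudoionone, a vinyl Grignard reagent and the C10 dialdehyde.
2. Salt 13 derives from (S)-α-ionone 11 (vinyl Grignard addition, then PPh3·HBr), and 11 from cross-metathesis of vinylcyclohexene 9 with methyl vinyl ketone.
3. The strategy rests on the skipped diene C4=C5–C6(H)–C7=C8 of the single cyclohexene ring, with the tertiary stereocentre C6 between the gem-dimethyl carbon C1 and C5. This pattern is what an alkenylpalladium at C5 leaves behind after adding to a C6=C7 alkene and departing toward C8.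
4. Compound 9 therefore comes from an asymmetric 6-exo Heck cyclisation with allylsilane termination of the (Z)-alkenyl iodide/(E)-allylsilane 8; this is the only ring-forming event.
5. Precursor 8 is made from 2,2-dimethylpent-4-enal 1 by Takai iodoolefination, Kumada coupling, hydroboration–oxidation, oxidation and a Z-selective iodoethylidene Wittig reaction.

Key step: step 6

**Assumptions**

- Pseudoionone 14 is used as the (3E,5E) isomer; any 5Z material in commercial samples is removed when salt 16 is crystallised.
- The sense of induction of BINAP cannot be predicted with confidence for this substrate. (R)-BINAP is written in step 6; (S)-BINAP is used instead if ketone 11 proves to be the 6R enantiomer by comparison with the known chiroptical data of α-ionone.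

**Route**

Step 1
Reactants: 1 2,2-dimethylpent-4-enal
Product: 2 (1E)-1-iodo-3,3-dimethylhexa-1,5-diene
Conditions: CrCl2 (6 equiv), CHI3 (2 equiv), THF, 0 °C → rt
Reagents that add atoms: iodoform, IC(I)I
Why: Takai iodoolefination, in which the geminal dichromium species formed from CHI3 and divalent chromium adds to the neopentyl aldehyde and eliminates to give the E-alkenyl iodide, while the terminal alkene is inert.

Step 2
Reactants: 2 (1E)-1-iodo-3,3-dimethylhexa-1,5-diene; 3 (trimethylsilyl)methylmagnesium chloride
Product: 4 trimethyl[(2E)-4,4-dimethylhepta-2,6-dien-1-yl]silane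
Conditions: Pd(PPh3)4 (3 mol %), THF, 0 °C → rt
Reagents that add atoms: none
Why: Kumada–Corriu coupling, in which oxidative addition of zerovalent palladium to the alkenyl iodide, transmetallation with a Grignard reagent that has no β-hydrogen and reductive elimination all proceed with retention, so the E geometry passes into the allylsilane.

Step 3
Reactants: 4 trimethyl[(2E)-4,4-dimethylhepta-2,6-dien-1-yl]silane
Product: 6 (5E)-4,4-dimethyl-7-(trimethylsilyl)hept-5-en-1-ol, via B-alkyl-9-borabicyclo[3.3.1]nonane 5 (not isolated)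
Conditions: 9-BBN (1.1 equiv), THF, 0 °C → rt; then NaOH, H2O2, 0 °C → rt
Reagents that add atoms: hydrogen peroxide, OO (the oxygen of 6); 9-borabicyclo[3.3.1]nonane, B1C2CCCC1CCC2 (boron of intermediate 5 only)
Why: Hydroboration–oxidation, in which 9-BBN adds anti-Markovnikov to the monosubstituted terminal alkene much faster than to the hindered neopentyl 1,2-disubstituted alkene, and alkaline peroxide oxidises the C–B bond while leaving the C–Si bond intact.

Step 4
Reactants: 6 (5E)-4,4-dimethyl-7-(trimethylsilyl)hept-5-en-1-ol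
Product: 7 (5E)-4,4-dimethyl-7-(trimethylsilyl)hept-5-enal
Conditions: Dess–Martin periodinane, NaHCO3, CH2Cl2, 0 °C → rt
Reagents that add atoms: none
Why: Dess–Martin oxidation under bicarbonate buffer should stop at the aldehyde and avoids the free acid that could protodesilylate the allylsilane.

Step 5
Reactants: 7 (5E)-4,4-dimethyl-7-(trimethylsilyl)hept-5-enal
Product: 8 (2Z,7E)-2-iodo-6,6-dimethyl-9-(trimethylsilyl)nona-2,7-diene
Conditions: EtPPh3I, n-BuLi, THF, rt; I2, −78 °C; NaHMDS, −20 °C; then 7, −78 °C → −20 °C
Reagents that add atoms: ethyltriphenylphosphonium iodide, CC[P+](c1ccccc1)(c1ccccc1)c1ccccc1.[I-]; iodine, II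
Why: Stork–Zhao-type α-iodoalkylidene Wittig olefination, in which the non-stabilised iodo ylide (made in the flask by iodination of ethylidenetriphenylphosphorane and deprotonation) reacts under kinetic control through the cis-oxaphosphetane and places iodine cis to the chain, the Z geometry that ring closure needs.

Step 6
Reactants: 8 (2Z,7E)-2-iodo-6,6-dimethyl-9-(trimethylsilyl)nona-2,7-diene
Product: 9 (6S)-1,5,5-trimethyl-6-vinylcyclohex-1-ene
Conditions: Pd2(dba)3·CHCl3 (5 mol %), (R)-BINAP (12 mol %), Ag3PO4 (1.1 equiv), DMF, 80 °C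
Reagents that add atoms: none
Why: Asymmetric intramolecular Mizoroki–Heck reaction with allylsilane termination: zerovalent palladium–BINAP inserts into the C5–I bond with retention of the Z geometry, Ag3PO4 removes iodide to give a cationic divalent alkenylpalladium that keeps both phosphorus atoms bound, and syn-carbopalladation across C6=C7 forms the C5–C6 bond. The ring closes in the 6-exo-trig mode, and C4=C5 ends up inside the cyclohexene because C3 and palladium sit cis on that alkene. The C6 stereocentre is set in this migratory insertion by the chiral diphosphine, which distinguishes the two faces of the E-configured C6=C7 alkene, the ligand antipode being chosen as stated in the assumptions. Palladium on C7 then leaves together with the silyl group on C8 (phosphate-assisted β-silyl elimination) faster than β-hydride loss from C6 or C8 can occur, so the C7=C8 vinyl group is released, C6–H stays and no palladium hydride forms that could move either alkene into conjugation. The step needs face selectivity and termination toward C8; the geometrically pure E-allylsilane with the bound chiral ligand secures the first and the silyl group the second, while the C1 gem-dimethyl group compresses the tether and favours closure. The closest known reaction type is the BINAP-controlled Heck cyclisation of aryl and alkenyl halides onto tethered allylsilanes, which gives vinyl-substituted tertiary stereocentres.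

Step 7
Reactants: 9 (6S)-1,5,5-trimethyl-6-vinylcyclohex-1-ene; 10 but-3-en-2-one (methyl vinyl ketone, 4 equiv)
Product: 11 (S)-α-ionone, (3E)-4-[(1S)-2,6,6-trimethylcyclohex-2-en-1-yl]but-3-en-2-one
Conditions: second-generation Hoveyda–Grubbs catalyst RuCl2(SIMes)(=CH-C6H4-2-OiPr) (5 mol %), 1,4-benzoquinone (10 mol %), CH2Cl2, 40 °C
Reagents that add atoms: none
Why: Olefin cross-metathesis, in which the hindered vinyl group of 9 does not homodimerise and the electron-poor enone dimerises only slowly, so the cross product should form selectively as the E-enone; benzoquinone suppresses ruthenium hydride-mediated migration of C7=C8 that would erase C6, and the trisubstituted ring alkene is inert.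

Step 8
Reactants: 11 (S)-α-ionone
Product: 12 (1E)-3-methyl-1-[(1S)-2,6,6-trimethylcyclohex-2-en-1-yl]penta-1,4-dien-3-ol (both C3 epimers)
Conditions: CH2=CHMgBr, THF, −20 °C → 0 °C; aq. NH4Cl
Reagents that add atoms: vinylmagnesium bromide, C=C[Mg]Br
Why: Grignard 1,2-addition to the enone carbonyl gives the tertiary bis-allylic alcohol as an epimer mixture, which is of no consequence because that carbon becomes trigonal in step 9, and C6 is untouched at low temperature.

Step 9
Reactants: 12 (1E)-3-methyl-1-[(1S)-2,6,6-trimethylcyclohex-2-en-1-yl]penta-1,4-dien-3-ol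
Product: 13 [(2E,4E)-3-methyl-5-[(1S)-2,6,6-trimethylcyclohex-2-en-1-yl]penta-2,4-dien-1-yl]triphenylphosphonium bromide
Conditions: PPh3·HBr, MeOH, 0 °C → rt; crystallisation
Reagents that add atoms: triphenylphosphine hydrobromide, c1ccc(cc1)P(c1ccccc1)c1ccccc1.Br
Why: Allylic transposition with phosphine capture, in which ionisation of the tertiary alcohol gives a pentadienyl cation that triphenylphosphine traps at the unhindered terminus C11 to give the conjugated 7E,9E salt, purified by crystallisation; C6 lies outside the delocalised cation and should keep its configuration.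

Step 10
Reactants: 14 (3E,5E)-pseudoionone
Product: 15 (4E,6E)-3,7,11-trimethyldodeca-1,4,6,10-tetraen-3-ol (racemic)
Conditions: CH2=CHMgBr, THF, −20 °C → 0 °C; aq. NH4Cl
Reagents that add atoms: vinylmagnesium bromide, C=C[Mg]Br
Why: Grignard 1,2-addition to the dienone carbonyl, the usual C2 extension of pseudoionone; the racemic carbinol centre disappears in step 11.

Step 11
Reactants: 15 (4E,6E)-3,7,11-trimethyldodeca-1,4,6,10-tetraen-3-ol
Product: 16 [(2E,4E,6E)-3,7,11-trimethyldodeca-2,4,6,10-tetraen-1-yl]triphenylphosphonium bromide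
Conditions: PPh3·HBr, MeOH, 0 °C → rt; crystallisation
Reagents that add atoms: triphenylphosphine hydrobromide, c1ccc(cc1)P(c1ccccc1)c1ccccc1.Br
Why: The same allylic transposition with phosphine capture as in step 9, in which the heptatrienyl cation is trapped at its primary terminus and crystallisation should deliver the all-E salt.

Step 12
Reactants: 16 [(2E,4E,6E)-3,7,11-trimethyldodeca-2,4,6,10-tetraen-1-yl]triphenylphosphonium bromide; 17 (2E,4E,6E)-2,7-dimethylocta-2,4,6-trienedial (2 equiv)
Product: 20 (all-E)-12′-apo-ψ-caroten-12′-al, via phosphorus ylide 18 (not isolated), via 11′Z aldehyde 19 (not isolated)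
Conditions: NaOMe, MeOH/CH2Cl2, 0 °C → rt, base added slowly to 16 and excess 17; then n-heptane, reflux
Reagents that add atoms: none
Why: Wittig olefination of the semistabilised allylic ylide with one formyl group of the symmetrical dialdehyde, which is kept in excess to suppress double condensation; the new C11′=C12′ bond forms as an E/Z mixture and the strained Z isomer is converted thermally into the all-E aldehyde.

Step 13
Reactants: 13 [(2E,4E)-3-methyl-5-[(1S)-2,6,6-trimethylcyclohex-2-en-1-yl]penta-2,4-dien-1-yl]triphenylphosphonium bromide; 20 (all-E)-12′-apo-ψ-caroten-12′-al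
Product: 23 (6S)-ε,ψ-carotene, via phosphorus ylide 21 (not isolated), via 11Z carotene isomer 22 (not isolated)
Conditions: NaOMe, MeOH/CH2Cl2, 0 °C → rt, argon, dark; then n-heptane, reflux; crystallisation
Reagents that add atoms: none
Why: Wittig olefination of the allylic ylide with the C25 polyenal forms C11=C12 and completes the C40 chain; the strained 11Z isomer formed alongside should isomerise to all-E on heating, and neither methoxide at 0 °C nor the thermal step should affect the non-conjugated ring alkene or the C6 stereocentre set in step 6.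

**Compound list**

1 | 2,2-dimethylpent-4-enal | C=CCC(C)(C)C=O | starting material
2 | (1E)-1-iodo-3,3-dimethylhexa-1,5-diene | C=CCC(C)(C)/C=C/I | intermediate
3 | (trimethylsilyl)methylmagnesium chloride | C[Si](C)(C)C[Mg]Cl | starting material
4 | trimethyl[(2E)-4,4-dimethylhepta-2,6-dien-1-yl]silane | C=CCC(C)(C)/C=C/C[Si](C)(C)C | intermediate
5 | 9-[(5E)-4,4-dimethyl-7-(trimethylsilyl)hept-5-en-1-yl]-9-borabicyclo[3.3.1]nonane | C[Si](C)(C)C/C=C/C(C)(C)CCCB1C2CCCC1CCC2 | intermediate
6 | (5E)-4,4-dimethyl-7-(trimethylsilyl)hept-5-en-1-ol | OCCCC(C)(C)/C=C/C[Si](C)(C)C | intermediate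
7 | (5E)-4,4-dimethyl-7-(trimethylsilyl)hept-5-enal | O=CCCC(C)(C)/C=C/C[Si](C)(C)C | intermediate
8 | (2Z,7E)-2-iodo-6,6-dimethyl-9-(trimethylsilyl)nona-2,7-diene | C/C(I)=C/CCC(C)(C)/C=C/C[Si](C)(C)C | intermediate
9 | (6S)-1,5,5-trimethyl-6-vinylcyclohex-1-ene | C=C[C@@H]1C(C)=CCCC1(C)C | intermediate
10 | but-3-en-2-one (methyl vinyl ketone) | CC(=O)C=C | starting material
11 | (S)-α-ionone, (3E)-4-[(1S)-2,6,6-trimethylcyclohex-2-en-1-yl]but-3-en-2-one | CC(=O)/C=C/[C@@H]1C(C)=CCCC1(C)C | intermediate
12 | (1E)-3-methyl-1-[(1S)-2,6,6-trimethylcyclohex-2-en-1-yl]penta-1,4-dien-3-ol (both C3 epimers) | C=CC(C)(O)/C=C/[C@@H]1C(C)=CCCC1(C)C | intermediate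
13 | [(2E,4E)-3-methyl-5-[(1S)-2,6,6-trimethylcyclohex-2-en-1-yl]penta-2,4-dien-1-yl]triphenylphosphonium bromide | c1ccccc1[P+](c1ccccc1)(c1ccccc1)C/C=C(C)/C=C/[C@@H]2C(C)=CCCC2(C)C.[Br-] | intermediate
14 | (3E,5E)-pseudoionone, (3E,5E)-6,10-dimethylundeca-3,5,9-trien-2-one | CC(C)=CCC/C(C)=C/C=C/C(C)=O | starting material
15 | (4E,6E)-3,7,11-trimethyldodeca-1,4,6,10-tetraen-3-ol (racemic) | C=CC(C)(O)/C=C/C=C(C)/CCC=C(C)C | intermediate
16 | [(2E,4E,6E)-3,7,11-trimethyldodeca-2,4,6,10-tetraen-1-yl]triphenylphosphonium bromide | CC(C)=CCC/C(C)=C/C=C/C(C)=C/C[P+](c1ccccc1)(c1ccccc1)c1ccccc1.[Br-] | intermediate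
17 | (2E,4E,6E)-2,7-dimethylocta-2,4,6-trienedial | O=C/C(C)=C/C=C/C=C(C)/C=O | starting material
18 | [(2E,4E,6E)-3,7,11-trimethyldodeca-2,4,6,10-tetraen-1-ylidene]triphenylphosphorane | CC(C)=CCC/C(C)=C/C=C/C(C)=C/C=P(c1ccccc1)(c1ccccc1)c1ccccc1 | intermediate
19 | (2E,4E,6E,8Z,10E,12E,14E)-2,7,11,15,19-pentamethylicosa-2,4,6,8,10,12,14,18-octaenal, the 11′Z isomer of 20 | CC(C)=CCC/C(C)=C/C=C/C(C)=C/C=C\C(C)=C\C=C\C=C(C)\C=O | intermediate
20 | (all-E)-12′-apo-ψ-caroten-12′-al, (2E,4E,6E,8E,10E,12E,14E)-2,7,11,15,19-pentamethylicosa-2,4,6,8,10,12,14,18-octaenal | CC(C)=CCC/C(C)=C/C=C/C(C)=C/C=C/C(C)=C/C=C/C=C(C)/C=O | intermediate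
21 | [(2E,4E)-3-methyl-5-[(1S)-2,6,6-trimethylcyclohex-2-en-1-yl]penta-2,4-dien-1-ylidene]triphenylphosphorane | c1ccccc1P(c1ccccc1)(c1ccccc1)=C/C=C(C)/C=C/[C@@H]2C(C)=CCCC2(C)C | intermediate
22 | (6S,11Z)-ε,ψ-carotene | CC(C)=CCC/C(C)=C/C=C/C(C)=C/C=C/C(C)=C/C=C/C=C(C)/C=C\C=C(C)\C=C\[C@@H]1C(C)=CCCC1(C)C | intermediate
23 | (6S)-ε,ψ-carotene, all-E (CNP0405345.2) | CC(C)=CCC/C(C)=C/C=C/C(C)=C/C=C/C(C)=C/C=C/C=C(C)/C=C/C=C(C)/C=C/[C@@H]1C(C)=CCCC1(C)C | target

**Step count**

Total: 13 steps. Longest linear sequence: 10 steps (steps 1–9 and 13); steps 10–12 form the convergent branch.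

**Steps most likely to fail, with fallbacks**

Step 6. The migratory insertion at the neopentyl alkene may be slow, so that β-hydride loss or protodesilylation competes, or the ligand may discriminate the alkene faces poorly. The fallback sets out from pseudoionone 14 and comes back at ketone 11, replacing steps 1–7 by classical chemistry. Cyclisation of 14 in 85% H3PO4 should give racemic α-ionone F1. Condensation of F1 with menthyl carbazate (its enantiomer chosen so that the 6S series crystallises; NaOAc, AcOH, EtOH) gives diastereomeric acylhydrazones, and fractional crystallisation should isolate the hydrazone of the 6S ketone, menthyl 2-[(2E,3E)-4-[(1S)-2,6,6-trimethylcyclohex-2-en-1-yl]but-3-en-2-ylidene]hydrazine-1-carboxylate F2. Mild two-phase exchange with aqueous oxalic acid releases 11.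

Step 7. Turnover at the doubly flanked vinyl group may be poor, or ruthenium hydride may migrate the double bond and erode C6. The fallback sets out from 9 and comes back at 11 without metathesis. Acetonitrile oxide (EtNO2, PhNCO, catalytic Et3N, toluene) should add regioselectively to the monosubstituted alkene to give 3-methyl-5-[(1S)-2,6,6-trimethylcyclohex-2-en-1-yl]-4,5-dihydro-1,2-oxazole F3. N–O cleavage and imine hydrolysis with Mo(CO)6 in MeCN/H2O give 4-hydroxy-4-[(1S)-2,6,6-trimethylcyclohex-2-en-1-yl]butan-2-one F4. MsCl and Et3N in CH2Cl2 form 4-oxo-2-[(1S)-2,6,6-trimethylcyclohex-2-en-1-yl]butan-2-yl methanesulfonate F5, which eliminates in the flask toward the ketone to give the E-enone 11.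

Step 5. The iodo ylide may decompose, deiodinated alkene may form, or Z-selectivity may be incomplete. The fallback sets out from aldehyde 7 and comes back at 8. Corey–Fuchs dibromoolefination (CBr4, PPh3, Et3N, CH2Cl2, 0 °C) gives (6E)-1,1-dibromo-5,5-dimethyl-8-(trimethylsilyl)octa-1,6-diene F6. Negishi monomethylation (MeZnCl, PdCl2(DPEphos), THF), selective for the bromide trans to the chain, gives (2Z,7E)-2-bromo-6,6-dimethyl-9-(trimethylsilyl)nona-2,7-diene F7. Copper-catalysed halogen exchange with retention (CuI, N,N′-dimethylethylenediamine, NaI, dioxane, 110 °C) then gives 8.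

**Further compounds**

F1 | step 6 | racemic α-ionone, (3E)-4-(2,6,6-trimethylcyclohex-2-en-1-yl)but-3-en-2-one | CC(=O)/C=C/C1C(C)=CCCC1(C)C
F2 | step 6 | menthyl 2-[(2E,3E)-4-[(1S)-2,6,6-trimethylcyclohex-2-en-1-yl]but-3-en-2-ylidene]hydrazine-1-carboxylate (the structure does not show the hand of the menthyl group) | CC1CCC(C(C1)OC(=O)N/N=C(C)/C=C/[C@@H]2C(C)=CCCC2(C)C)C(C)C
F3 | step 7 | 3-methyl-5-[(1S)-2,6,6-trimethylcyclohex-2-en-1-yl]-4,5-dihydro-1,2-oxazole (C5 epimers) | CC1=NOC(C1)[C@@H]2C(C)=CCCC2(C)C
F4 | step 7 | 4-hydroxy-4-[(1S)-2,6,6-trimethylcyclohex-2-en-1-yl]butan-2-one (C4 epimers) | CC(=O)CC(O)[C@@H]1C(C)=CCCC1(C)C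
F5 | step 7 | 4-oxo-2-[(1S)-2,6,6-trimethylcyclohex-2-en-1-yl]butan-2-yl methanesulfonate (epimers) | CC(=O)CC(OS(C)(=O)=O)[C@@H]1C(C)=CCCC1(C)C
F6 | step 5 | (6E)-1,1-dibromo-5,5-dimethyl-8-(trimethylsilyl)octa-1,6-diene | BrC(Br)=CCCC(C)(C)/C=C/C[Si](C)(C)C
F7 | step 5 | (2Z,7E)-2-bromo-6,6-dimethyl-9-(trimethylsilyl)nona-2,7-diene | C/C(Br)=C/CCC(C)(C)/C=C/C[Si](C)(C)C
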